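**Retrosynthetic overview**
- The strategy rests on C6–Br sitting between the oxygenated C5 and the formyl-bearing C1. C1–C5 are the five ring carbons of cyclotene (C4 ketone carbon, C5 enol carbon, C1 methyl-bearing carbon, C2 and C3 the two CH2 groups), the methyl group is the latent CHO, and C6 is an inserted CBr unit.
- CHO comes from ArCHBr2, made from ArCH3 by radical dibromination on the catechol diacetate; C2–Br and C3–Br come from electrophilic bromination of 3-bromo-4-methylcatechol 8.
- Catechol 8 is the aromatic tautomer of ene-dione 7, which comes from bromoenone ketal 6; 6 arises by dibromocarbene (from bromoform 4) ring expansion of silyl enol ether 3, forming C5–C6 and C6–C1.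
- Precursor 3 comes from cyclotene 1 by O-silylation and dioxolane formation.
- Ring order: the cyclopentene of cyclotene is the only carbocycle; it is expanded to the six-membered ring, which aromatizes without an oxidant.

Key step: step 3

Remark: the target is achiral and is numbered C1 (formyl-bearing carbon), C2, C3 and C6 (Br), C4 and C5 (OH); cyclotene is taken as its enol tautomer, and the racemic, non-isolated compound 5 is the only chiral compound of the route.

**Route**

Step 1
Reactants: 1 2-hydroxy-3-methylcyclopent-2-en-1-one (cyclotene)
Product: 2 2-(tert-butyldimethylsilyloxy)-3-methylcyclopent-2-en-1-one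
Conditions: TBSCl, imidazole, DMF, 0 °C to rt
Reagents that add atoms: tert-butyldimethylsilyl chloride, CC(C)(C)[Si](C)(C)Cl
Why: Cyclotene exists as its enol, and imidazole-mediated silyl ether formation silylates the acidic diosphenol hydroxyl on oxygen, fixing the enol double bond between the oxygenated carbon and the methyl-bearing carbon.

Step 2
Reactants: 2 2-(tert-butyldimethylsilyloxy)-3-methylcyclopent-2-en-1-one
Product: 3 6-(tert-butyldimethylsilyloxy)-7-methyl-1,4-dioxaspiro[4.4]non-6-ene
Conditions: (TMSOCH2)2, TMSOTf (5 mol %), CH2Cl2, −78 to −30 °C; pyridine quench, aq. NaHCO3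
Reagents that add atoms: 1,2-bis(trimethylsilyloxy)ethane, C[Si](C)(C)OCCO[Si](C)(C)C
Why: Noyori dioxolanation, in which the silyl triflate activates the only carbonyl group, the bis-silyl glycol ether delivers the diol, and irreversible formation of hexamethyldisiloxane under aprotic conditions at low temperature leaves the silyl enol ether and the position of its double bond untouched.

Step 3
Reactants: 3 6-(tert-butyldimethylsilyloxy)-7-methyl-1,4-dioxaspiro[4.4]non-6-ene; 4 bromoform
Product: 8 3-bromo-4-methylbenzene-1,2-diol, via dibromocyclopropane 5 (not isolated), via bromoenone ketal 6 (not isolated), via bromo ene-dione 7 (not isolated)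
Conditions: CHBr3, KOt-Bu, pentane, −30 °C to rt; solvent exchange, then 3 M aq. HCl, THF, 50 °C, under argon
Reagents that add atoms: bromoform 4, BrC(Br)Br; water, O
Why: α-Elimination of bromoform by tert-butoxide gives singlet dibromocarbene, an electrophile that adds in a concerted [2+1] cheletropic step to the only C=C bond of 3, the electron-rich tetrasubstituted silyl enol ether, closing the three-membered ring of 5 and forming C5–C6 and C6–C1. The strained 1-silyloxy-6,6-dibromobicyclo[3.1.0]hexane then opens by disrotatory two-electron electrocyclic cleavage of the bond shared by the three- and five-membered rings while the endo bromide leaves, pushed by the oxygen lone pair, so the six-membered ring arises by ring expansion and not by an end-to-end cyclization; loss of the silyl group from the resulting oxocarbenium ion gives the 2-bromoenone 6. The closest known reaction type is the dihalocarbene one-carbon ring expansion of cyclic silyl enol ethers to 2-halocycloalk-2-enones. Aqueous acid then hydrolyses the dioxolane, and dione 7, a keto tautomer of the catechol, aromatizes by two proton shifts without any oxidant. No stereocentre survives the step (the two ring-fusion centres of racemic 5 are lost on opening), and the only selectivity needed, the site of carbon insertion, is fixed by the position of the enol ether double bond between the oxygenated carbon and the methyl-bearing carbon, the dioxolane preventing an enol ether on the other side.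

Step 4
Reactants: 8 3-bromo-4-methylbenzene-1,2-diol
Product: 9 3,4,6-tribromo-5-methylbenzene-1,2-diol
Conditions: Br2 (2.2 equiv), AcOH, 15 °C to rt
Reagents that add atoms: bromine, BrBr
Why: Electrophilic aromatic substitution, in which both remaining ring hydrogens sit ortho or para to a free phenolic hydroxyl so that two equivalents of bromine fill them, and no regiochemical question arises because every open position is to be brominated.

Step 5
Reactants: 9 3,4,6-tribromo-5-methylbenzene-1,2-diol
Product: 10 3,4,6-tribromo-5-methyl-1,2-phenylene diacetate
Conditions: Ac2O, pyridine, DMAP (cat.), CH2Cl2, rt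
Reagents that add atoms: acetic anhydride, CC(=O)OC(C)=O
Why: DMAP-catalysed acyl transfer converts both phenols into acetates, masking the oxidizable catechol before the radical bromination of the next step.

Step 6
Reactants: 10 3,4,6-tribromo-5-methyl-1,2-phenylene diacetate
Product: 11 3,4,6-tribromo-5-(dibromomethyl)-1,2-phenylene diacetate
Conditions: NBS (2.5 equiv), AIBN (cat.), PhCF3, reflux
Reagents that add atoms: N-bromosuccinimide, O=C1CCC(=O)N1Br
Why: Wohl–Ziegler radical bromination, in which the methyl group carries the only weak C–H bonds of a fully substituted, electron-poor ring, so benzylic hydrogen abstraction and bromine transfer occur twice, while the two flanking bromines make a third substitution too slow to compete.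

Step 7
Reactants: 11 3,4,6-tribromo-5-(dibromomethyl)-1,2-phenylene diacetate
Product: 13 2,3,6-tribromo-4,5-dihydroxybenzaldehyde, via dibromomethyl catechol 12 (not isolated)
Conditions: 3 M aq. HCl, 1,4-dioxane, 90 °C, under argon
Reagents that add atoms: water, O
Why: Acid-catalysed ester hydrolysis frees the catechol, after which the hydroxyl para to the dibromomethyl group assists ionization of the geminal dibromide (through a para-quinone methide) and water converts it into the aldehyde, which should be stable under the acidic, oxygen-free conditions.

**Compound list**
1 | 2-hydroxy-3-methylcyclopent-2-en-1-one (cyclotene) | CC1=C(O)C(=O)CC1 | starting material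
2 | 2-(tert-butyldimethylsilyloxy)-3-methylcyclopent-2-en-1-one | CC1=C(O[Si](C)(C)C(C)(C)C)C(=O)CC1 | intermediate
3 | 6-(tert-butyldimethylsilyloxy)-7-methyl-1,4-dioxaspiro[4.4]non-6-ene | CC1=C(O[Si](C)(C)C(C)(C)C)C2(CC1)OCCO2 | intermediate
4 | bromoform | BrC(Br)Br | starting material
5 | 6,6-dibromo-1-(tert-butyldimethylsilyloxy)-5-methylspiro[bicyclo[3.1.0]hexane-2,2'-[1,3]dioxolane] (racemic; cis ring fusion is the only one possible) | CC12CCC3(OCCO3)C1(O[Si](C)(C)C(C)(C)C)C2(Br)Br | intermediate
6 | 7-bromo-8-methyl-1,4-dioxaspiro[4.5]dec-7-en-6-one | CC1=C(Br)C(=O)C2(CC1)OCCO2 | intermediate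
7 | 3-bromo-4-methylcyclohex-3-ene-1,2-dione | CC1=C(Br)C(=O)C(=O)CC1 | intermediate
8 | 3-bromo-4-methylbenzene-1,2-diol | Cc1ccc(O)c(O)c1Br | intermediate
9 | 3,4,6-tribromo-5-methylbenzene-1,2-diol | Cc1c(Br)c(O)c(O)c(Br)c1Br | intermediate
10 | 3,4,6-tribromo-5-methyl-1,2-phenylene diacetate | Cc1c(Br)c(OC(C)=O)c(OC(C)=O)c(Br)c1Br | intermediate
11 | 3,4,6-tribromo-5-(dibromomethyl)-1,2-phenylene diacetate | BrC(Br)c1c(Br)c(OC(C)=O)c(OC(C)=O)c(Br)c1Br | intermediate
12 | 3,4,6-tribromo-5-(dibromomethyl)benzene-1,2-diol | BrC(Br)c1c(Br)c(O)c(O)c(Br)c1Br | intermediate
13 | 2,3,6-tribromo-4,5-dihydroxybenzaldehyde | O=Cc1c(Br)c(O)c(O)c(Br)c1Br | target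

**Totals**
Total step count: 7. Longest linear sequence: 7 steps.

**Steps most likely to fail**

1. Step 3. Several processes could go wrong:
   - The carbene may add too slowly to the hindered tetrasubstituted alkene and be consumed by tert-butoxide instead.
   - Remaining base may deprotonate the bromoenone at its γ-position, so that a second carbene is taken up.
   - During the acid stage the ring-opened dioxolane may lose a proton instead of capturing water, which would aromatize to a 2-hydroxyethyl aryl ether in place of the free catechol.

   Fallback: the one-carbon expansion would be done without halogen and the C6 bromine brought in afterwards. From 3, Simmons–Smith cyclopropanation of the silyl enol ether (Et2Zn, CH2I2, CH2Cl2, 0 °C) would give 1-(tert-butyldimethylsilyloxy)-5-methylspiro[bicyclo[3.1.0]hexane-2,2'-[1,3]dioxolane] F1. Oxidative opening of the silyloxycyclopropane with FeCl3 in DMF (Saegusa ring expansion) would cleave the ring-fusion bond toward the tertiary radical and give 8-chloro-8-methyl-1,4-dioxaspiro[4.5]decan-6-one F2. NaOAc in MeOH would then eliminate HCl to give 8-methyl-1,4-dioxaspiro[4.5]dec-7-en-6-one F3. Aqueous HCl in THF would remove the dioxolane; 4-methylcyclohex-3-ene-1,2-dione F4 would tautomerize to 4-methylbenzene-1,2-diol F5. Bromine (3.3 equiv, AcOH) would then fill all three ring positions, so the route is rejoined at 9 and steps 5 to 7 follow unchanged.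

2. Step 2. The silyl triflate may ionize the newly formed allylic ketal, opening the way to silyl transfer, double-bond migration or Mukaiyama-type self-condensation of the enol ether with an oxocarbenium ion; ketalization of the hindered conjugated carbonyl may also be slow.

   Fallback: the order of protection is reversed. From 1, acid-catalysed ketalization with ethylene glycol (1.1 equiv, TsOH, benzene, Dean–Stark) is expected to occur at the only carbonyl group that the enol tautomer exposes, the one remote from the methyl group, and after ketonization of the enol to give 7-methyl-1,4-dioxaspiro[4.4]nonan-6-one F6. This ketone has a single enolizable position, so deprotonation with KN(SiMe3)2 and O-silylation with TBSCl (THF, −78 °C) can only lead to 3, where the route is rejoined.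

3. Step 6. The second benzylic hydrogen abstraction may stall because the two ortho bromines shield the bromomethyl group, leaving a mixture of mono- and dibromide.

   Fallback: the aldehyde oxidation state is reached by oxidation of the monobromide instead of a second halogenation. From 10, one equivalent of NBS (AIBN, PhCF3, reflux) would give 3,4,6-tribromo-5-(bromomethyl)-1,2-phenylene diacetate F7. Kornblum oxidation (DMSO, NaHCO3, 80 °C, under argon) would convert it into 3,4,6-tribromo-5-formyl-1,2-phenylene diacetate F8; any acetate lost at this stage is of no consequence. Acidic hydrolysis of the acetates (3 M aq. HCl, 1,4-dioxane, 90 °C) would then give 13.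

Further compounds
F1 | step 3 | 1-(tert-butyldimethylsilyloxy)-5-methylspiro[bicyclo[3.1.0]hexane-2,2'-[1,3]dioxolane] (racemic) | CC12CCC3(OCCO3)C1(O[Si](C)(C)C(C)(C)C)C2
F2 | step 3 | 8-chloro-8-methyl-1,4-dioxaspiro[4.5]decan-6-one (racemic) | CC1(Cl)CC(=O)C2(CC1)OCCO2
F3 | step 3 | 8-methyl-1,4-dioxaspiro[4.5]dec-7-en-6-one | CC1=CC(=O)C2(CC1)OCCO2
F4 | step 3 | 4-methylcyclohex-3-ene-1,2-dione | CC1=CC(=O)C(=O)CC1
F5 | step 3 | 4-methylbenzene-1,2-diol | Cc1ccc(O)c(O)c1
F6 | step 2 | 7-methyl-1,4-dioxaspiro[4.4]nonan-6-one (racemic) | CC1CCC2(OCCO2)C1=O
F7 | step 6 | 3,4,6-tribromo-5-(bromomethyl)-1,2-phenylene diacetate | CC(=O)Oc1c(Br)c(CBr)c(Br)c(Br)c1OC(C)=O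
F8 | step 6 | 3,4,6-tribromo-5-formyl-1,2-phenylene diacetate | CC(=O)Oc1c(Br)c(C=O)c(Br)c(Br)c1OC(C)=O
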